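The product of this flask comes as a pair, the target and the isomer of the product, and we want the ratio of the isomer to the target at the times asked below.

| flask | solid substrate | other conformer | remark | time |
|---|---|---|---|---|
| gamma | 0.067 M | 0.025 M | run made earlier |  |
| theta | 0.15 M | 0.025 M | run made earlier |  |
| flask | 0.10 M | 0.0250 M |  | 10 d |

| run | time / d | isomer of the product / % | target / % |
|---|---|---|---|
| gamma | 1.04 | 8.5 | 9.4 |
| gamma | 1.67 | 8.4 | 9.6 |
| gamma | 2.00 | 8.6 | 9.3 |
| gamma | 3.00 | 8.5 | 10.1 |
| gamma | 5.00 | 8.1 | 9.5 |
| gamma | 8.00 | 8.7 | 9.9 |
| gamma | 12.0 | 8.5 | 10.1 |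
| theta | 1.04 | 5.0 | 4.6 |
| theta | 1.67 | 5.0 | 5.7 |
| theta | 2.00 | 5.0 | 5.6 |
| theta | 3.00 | 4.9 | 5.6 |
| theta | 5.00 | 4.4 | 5.4 |
| theta | 8.00 | 5.1 | 5.0 |
| theta | 12.0 | 4.6 | 5.4 |

(scatter of a reading: 0.3 percentage points)

- ratio of isomer of the product to target at 10 min
- ratio of isomer of the product to target at 6.0 h
- ratio of isomer of the product to target at 10 d

- solid, in amounts per volume of the solution: solid substrate
- the analysis behind the earlier runs scatters by 0.3 percentage points, standard deviation
- at the start none of the solid substrate is in solution

At the bench we use a rule of thumb: once two isomers read flat, take the ratio of the flat readings. In the gamma run the isomer reads 8.5% at 1.04 d and 8.5% at 12.0 d, a difference no larger than the scatter of 0.3 percentage points. Over the whole of each run, the ratio of the summed readings is 0.873 in gamma and 0.912 in theta. Our flask holds more solid substrate than gamma and less than theta, so we take their mean, 0.892.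

The rule has a border, and we find it by counting. The settling count is the time asked divided by the time of the earliest reading; at one or above, the flask has had at least as long as the gamma run had at its first reading. For this flask, 10 d gives 9.62, so the rule applies. But 10 min gives 0.00668 and 6.0 h gives 0.240, both below one, and no reading speaks for those times. We commit to 0.892 at 10 d and to no number earlier.

The forecast stands at 0.9, 0.9 and 0.89, with the remark "The kinetic ratio could differ substantially". The flask gives 13.3, 1.68 and 0.880.

    starting material ⇌ other conformer (K = 0.110, k = 6.40 × 10⁻⁵ s⁻¹)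
    starting material + target → side product (k = 0.0130 L mol⁻¹ s⁻¹)
    2 other conformer → homo dimer (k = 0.00150 L mol⁻¹ s⁻¹)
    solid substrate ⇌ starting material, rate k4*(cs4 - [starting material]) while solid is left; crystals form when [starting material] > cs4 (solubility = 0.0910 M, k = 3.60 × 10⁻⁵ s⁻¹)
    starting material → target (k = 6.50 × 10⁻⁵ s⁻¹)
    other conformer → isomer of the product (k = 2.50 × 10⁻⁴ s⁻¹)
    target ⇌ isomer of the product (K = 0.880, k = 4.30 × 10⁻⁵ s⁻¹)

In this flask the ratio passes from kinetic to thermodynamic control, and counts of 0.00668, 0.240 and 9.62 stand beside the values just given, in that order. The relaxation half-life of target and isomer of the product by their interconversion alone is 0.0873 d, longer than 10 min and shorter than 10 d. The neighbour flask with 0.025 M of solid substrate, at the same count of 9.62, gives 0.880, with its target at 15.8%.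

Readings and results stem from a simulated flask from invented constants; the scatter is artificial.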